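The target is read as a (−)-shikimic acid ring whose alkene has been moved: the C3, C4 and C5 oxygens are kept, the carboxyl carbon becomes CH2OBz, and the benzoyloxy carbon is the former vinylic C2. Everything rests on a Schenck ene reaction of singlet oxygen with the C1=C2 enoate of the cyclohexene ring. In one operation it forms the C2–O bond, takes the pseudoaxial C6–H geminal to the ester and shifts the alkene to C1=C6. The precursor is methyl shikimate carrying a trans-fused butane-2,3-diacetal (dioxane ring) on O4/O5 and a pseudoaxial silyl ether on O3, which together fix the half-chair and shield one face.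

Key step: step 3

Remark: shikimate numbering is kept for every compound (C1 carries the carboxyl-derived carbon C7; O3, O4 and O5 are the original hydroxyl oxygens). The cyclic orthoester F5 is taken as a mixture at its orthoester carbon, which disappears when it is opened.

Step 1
Reactants: 1 (−)-shikimic acid
Product: 3 methyl shikimate 4,5-O-butane-2,3-diacetal (trans-fused dioxane on O4/O5; both methoxy groups axial; 3-OH free), via methyl shikimate 2 (not isolated)
Conditions: CSA (cat.), MeOH, reflux; then butane-2,3-dione, HC(OMe)3, reflux; NaHCO3 quench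
Reagents that add atoms: methanol, CO; butane-2,3-dione, CC(=O)C(C)=O; trimethyl orthoformate, COC(OC)OC
Why: Fischer esterification followed by acid-catalysed butane-2,3-diacetal formation under thermodynamic control should engage only the trans-diequatorial 4,5-diol as a trans-fused dioxane whose two new acetal centres are fixed by the anomeric effect, leaving the 3-OH free.

Step 2
Reactants: 3 methyl shikimate 4,5-O-butane-2,3-diacetal
Product: 4 3-O-tert-butyldimethylsilyl ether of 3
Conditions: TBSOTf, 2,6-lutidine, CH2Cl2, −78 → 0 °C
Reagents that add atoms: tert-butyldimethylsilyl triflate, CC(C)(C)[Si](C)(C)OS(=O)(=O)C(F)(F)F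
Why: Silyl ether formation with a silyl triflate and a hindered base should cap the pseudoaxial secondary 3-OH without touching a stereocentre and installs the bulky, non-hydrogen-bonding group needed for face control.

Step 3
Reactants: 4 3-O-TBS methyl shikimate diacetal
Product: 6 methyl 2-hydroxy-3-silyloxy cyclohex-6-ene-1-carboxylate (alkene now C1=C6; new C2–OH trans to O3; diacetal kept), via allylic hydroperoxide 5 (not isolated)
Conditions: O2, 5,10,15,20-tetraphenylporphyrin (cat.), visible light, CDCl3 (filtered through basic Al2O3), 0 °C; then PPh3, 0 °C → rt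
Reagents that add atoms: dioxygen, O=O
Why: Proposed new method: singlet oxygen should add to the C1=C2 enoate through a perepoxide-like transition state in which the inner oxygen bonds to the β-carbon C2 and the outer oxygen removes the pseudoaxial hydrogen from C6 (the carbon geminal to the ester) on the same face, so that the alkene moves to C1=C6, stays conjugated and leaves hydroperoxide 5, whose O–O bond triphenylphosphine then reduces without base to give 6. The closest known reaction type is the Schenck ene reaction of tiglate-type α,β-unsaturated esters, which gives β-hydroperoxy α-alkylidene esters by the same geminal hydrogen abstraction; a γ-oxygenated cyclohexene-1-carboxylate has not served as the ene partner, which is why the step is labelled. No ring is closed. The only new stereocentre, C2, is controlled by the trans-fused diacetal ring, which freezes the half-chair so that the C3 silyloxy group stands pseudoaxial on one face while the single well-aligned allylic hydrogen, pseudoaxial C6–H, lies on the other; oxygen should therefore arrive anti to O3 and C2–O should end trans to C3–O. The step needs geminal regioselectivity and anti facial selectivity: the ester directs oxygen to C2 and the C3–H is pseudoequatorial and on an oxygen-bearing carbon, which should suppress the alternative, while the silyl ether shields its face and cannot guide oxygen syn as a free hydroxyl would. The enoate is electron-poor, so a solvent with a long singlet-oxygen lifetime, low temperature and prolonged irradiation with fresh sensitiser are planned.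

Step 4
Reactants: 6 C2 hydroxy enoate
Product: 7 allylic 1,3-diol (C7 CH2OH and C2–OH; 3-OTBS and diacetal kept)
Conditions: i-Bu2AlH (excess), CH2Cl2, −78 °C; aq. KNaC4H4O6
Reagents that add atoms: none
Why: Hydride 1,2-reduction of a conjugated ester by i-Bu2AlH at low temperature (the first equivalent is spent on the C2 hydroxyl) is routine for β-hydroxy α-alkylidene esters and should leave the silyl ether, the diacetal and all stereocentres alone.

Step 5
Reactants: 7 allylic 1,3-diol; 8 benzoyl chloride
Product: 9 dibenzoate (C7–OBz and C2–OBz; 3-OTBS and diacetal kept)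
Conditions: BzCl (2.5 equiv), pyridine, DMAP (cat.), CH2Cl2, 0 °C → rt
Reagents that add atoms: benzoyl chloride (second equivalent), O=C(Cl)c1ccccc1
Why: DMAP-catalysed O-acylation with two or more equivalents of benzoyl chloride esterifies both the primary and the secondary allylic alcohol at oxygen with retention at C2, and the diacetal holds O2 and O3 trans-diaxial so that neither silyl nor acyl groups can shift between them.

Step 6
Reactants: 9 dibenzoate
Product: 10 dibenzoate with free axial 3-OH (diacetal kept)
Conditions: HF·pyridine, pyridine, THF, 0 °C → rt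
Reagents that add atoms: none
Why: Fluoride-driven Si–O cleavage in a pyridine-buffered, slightly acidic medium should remove the silyl ether while benzoates and the diacetal survive, and the locked trans-diaxial geometry blocks benzoyl migration from O2 to the freed O3.

Step 7
Reactants: 10 3-hydroxy dibenzoate
Product: 11 3-O-acetate dibenzoate diacetal
Conditions: Ac2O, pyridine, DMAP (cat.), CH2Cl2, 0 °C → rt
Reagents that add atoms: acetic anhydride, CC(=O)OC(C)=O
Why: DMAP-catalysed acetylation of the axial secondary 3-OH is a standard esterification that should outpace any acyl scrambling and leaves the C3 configuration intact.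

Step 8
Reactants: 11 3-O-acetate dibenzoate diacetal
Product: 12 target, [(3R,4S,5S,6S)-5-acetoxy-6-(benzoyloxy)-3,4-dihydroxycyclohex-1-en-1-yl]methyl benzoate
Conditions: TFA/H2O (9:1), 0 °C → rt, short contact; toluene co-evaporation
Reagents that add atoms: none
Why: Acid-catalysed hydrolysis of the bis-ketal through oxocarbenium ions should free the 4,5-diol with every ring C–O bond intact, and the short, base-free exposure is chosen to keep the esters in place, since acyl migration to the cis 4-OH is mainly base-promoted.

Compound list
1 | (−)-shikimic acid, (3R,4S,5R)-3,4,5-trihydroxycyclohex-1-ene-1-carboxylic acid | O=C(O)C1=C[C@@H](O)[C@@H](O)[C@H](O)C1 | starting material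
2 | methyl shikimate | COC(=O)C1=C[C@@H](O)[C@@H](O)[C@H](O)C1 | intermediate
3 | methyl shikimate 4,5-O-butane-2,3-diacetal (trans-fused 2,3-dimethoxy-2,3-dimethyl-1,4-dioxane on O4/O5, both acetal carbons S, 3-OH free) | COC(=O)C1=C[C@@H](O)[C@H]2O[C@](C)(OC)[C@@](C)(OC)O[C@@H]2C1 | intermediate
4 | 3-O-tert-butyldimethylsilyl ether of 3 | COC(=O)C1=C[C@@H](O[Si](C)(C)C(C)(C)C)[C@H]2O[C@](C)(OC)[C@@](C)(OC)O[C@@H]2C1 | intermediate
5 | allylic hydroperoxide: methyl 2-hydroperoxy-3-O-TBS-4,5-O-diacetal cyclohex-6-ene-1-carboxylate, 2-OOH trans to 3-OTBS | COC(=O)C1=C[C@H]2O[C@](C)(OC)[C@@](C)(OC)O[C@@H]2[C@H](O[Si](C)(C)C(C)(C)C)[C@H]1OO | intermediate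
6 | C2 allylic alcohol (hydroxy enoate), 2-OH trans to 3-OTBS, alkene C1=C6 | COC(=O)C1=C[C@H]2O[C@](C)(OC)[C@@](C)(OC)O[C@@H]2[C@H](O[Si](C)(C)C(C)(C)C)[C@H]1O | intermediate
7 | allylic 1,3-diol (C7 CH2OH, C2–OH), 3-OTBS, diacetal | OCC1=C[C@H]2O[C@](C)(OC)[C@@](C)(OC)O[C@@H]2[C@H](O[Si](C)(C)C(C)(C)C)[C@H]1O | intermediate
8 | benzoyl chloride | O=C(Cl)c1ccccc1 | starting material
9 | C7,C2-dibenzoate, 3-OTBS, diacetal | O=C(OCC1=C[C@H]2O[C@](C)(OC)[C@@](C)(OC)O[C@@H]2[C@H](O[Si](C)(C)C(C)(C)C)[C@H]1OC(=O)c1ccccc1)c1ccccc1 | intermediate
10 | C7,C2-dibenzoate with free 3-OH, diacetal | O=C(OCC1=C[C@H]2O[C@](C)(OC)[C@@](C)(OC)O[C@@H]2[C@H](O)[C@H]1OC(=O)c1ccccc1)c1ccccc1 | intermediate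
11 | 3-O-acetate C7,C2-dibenzoate, diacetal | O=C(OCC1=C[C@H]2O[C@](C)(OC)[C@@](C)(OC)O[C@@H]2[C@H](OC(C)=O)[C@H]1OC(=O)c1ccccc1)c1ccccc1 | intermediate
12 | CNP0213675.1, [(3R,4S,5S,6S)-5-acetoxy-6-(benzoyloxy)-3,4-dihydroxycyclohex-1-en-1-yl]methyl benzoate | CC(=O)O[C@H]1[C@@H](O)[C@H](O)C=C(COC(=O)c2ccccc2)[C@@H]1OC(=O)c1ccccc1 | target

Total step count: 8. Longest linear sequence: 8 steps (1 to 12; benzoyl chloride 8 is bought).

Steps most likely to fail

Step 3 (labelled step). What may go wrong: the electron-poor enoate, further deactivated by the allylic silyloxy group, may be attacked so slowly by singlet oxygen that sensitiser bleaching and hydroperoxide decomposition outrun the ene reaction, or oxygen may arrive with poor facial discrimination. The fallback uses known chemistry, sets out from 4 and returns at 7. Catalytic OsO4 with N-methylmorpholine N-oxide in acetone/water would dihydroxylate the enoate on the face anti to the pseudoaxial silyl ether to give the methyl 1,2-cis-dihydroxy ester F1. Ac2O, pyridine and DMAP would acetylate only its secondary C2 hydroxyl to give the C2 monoacetate F2. The Burgess reagent in warm toluene would then dehydrate the tertiary C1 alcohol by syn-elimination; in the locked chair only the axial C6–H is cis to the leaving group (C2–H is trans), so the alkene should form at C1=C6 to give the 2-acetoxy enoate F3. Excess i-Bu2AlH at −78 °C would finally reduce the methyl ester and cleave the acetate in one operation, giving diol 7.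

Step 8. What may go wrong: acetyl migration from O3 to the neighbouring cis O4 as it is unmasked, or acid-promoted loss of the allylic C2 benzoate. The fallback sets out from 10 and returns at 12. The diacetal would be hydrolysed first (TFA/H2O), while no acetate is present, to give the 3,4,5-triol dibenzoate F4. Trimethyl orthoacetate with catalytic CSA would tie its cis-3,4-diol into the cyclic methyl orthoacetate F5. Mild aqueous acetic acid would then open this orthoester to the axial ester and equatorial alcohol, the usual stereoelectronic outcome, which places the acetate on O3 and frees the 4-OH, giving 12.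

Step 6. What may go wrong: slow cleavage of the hindered axial silyl ether, with benzoate loss or erosion of the diacetal if the fluoride conditions have to be forced. The fallback sets out from 3 and returns at 10. The 3-OH would be protected with TESOTf and 2,6-lutidine as the much more labile triethylsilyl ether F6. The same photooxygenation and phosphine reduction would give the triethylsilyl allylic alcohol F8 by way of the triethylsilyl allylic hydroperoxide F7. i-Bu2AlH would then give the triethylsilyl diol F9, and benzoyl chloride 8 (two equivalents or more) with pyridine and DMAP the triethylsilyl dibenzoate F10. The triethylsilyl group would be removed with AcOH/THF/H2O at room temperature, without fluoride, giving 10.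

Further compounds
F1 | step 3 | methyl 1,2-cis-dihydroxy ester (1-OH and 2-OH anti to 3-OTBS, diacetal kept) | COC(=O)[C@]1(O)C[C@H]2O[C@](C)(OC)[C@@](C)(OC)O[C@@H]2[C@H](O[Si](C)(C)C(C)(C)C)[C@H]1O
F2 | step 3 | C2 monoacetate of F1 (tertiary 1-OH free) | COC(=O)[C@]1(O)C[C@H]2O[C@](C)(OC)[C@@](C)(OC)O[C@@H]2[C@H](O[Si](C)(C)C(C)(C)C)[C@H]1OC(C)=O
F3 | step 3 | 2-acetoxy enoate (alkene C1=C6, 3-OTBS, diacetal) | COC(=O)C1=C[C@H]2O[C@](C)(OC)[C@@](C)(OC)O[C@@H]2[C@H](O[Si](C)(C)C(C)(C)C)[C@H]1OC(C)=O
F4 | step 8 | 3,4,5-triol C7,C2-dibenzoate | O=C(OCC1=C[C@@H](O)[C@H](O)[C@H](O)[C@H]1OC(=O)c1ccccc1)c1ccccc1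
F5 | step 8 | cyclic 3,4-O-(1-methoxyethylidene) orthoacetate of F4 (mixture at the orthoester carbon) | O=C(OCC1=C[C@@H](O)[C@@H]2OC(C)(OC)O[C@@H]2[C@H]1OC(=O)c1ccccc1)c1ccccc1
F6 | step 6 | 3-O-triethylsilyl ether of 3 | COC(=O)C1=C[C@@H](O[Si](CC)(CC)CC)[C@H]2O[C@](C)(OC)[C@@](C)(OC)O[C@@H]2C1
F7 | step 6 | triethylsilyl allylic hydroperoxide (not isolated) | COC(=O)C1=C[C@H]2O[C@](C)(OC)[C@@](C)(OC)O[C@@H]2[C@H](O[Si](CC)(CC)CC)[C@H]1OO
F8 | step 6 | triethylsilyl allylic alcohol (hydroxy enoate) | COC(=O)C1=C[C@H]2O[C@](C)(OC)[C@@](C)(OC)O[C@@H]2[C@H](O[Si](CC)(CC)CC)[C@H]1O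
F9 | step 6 | triethylsilyl diol | OCC1=C[C@H]2O[C@](C)(OC)[C@@](C)(OC)O[C@@H]2[C@H](O[Si](CC)(CC)CC)[C@H]1O
F10 | step 6 | triethylsilyl dibenzoate | O=C(OCC1=C[C@H]2O[C@](C)(OC)[C@@](C)(OC)O[C@@H]2[C@H](O[Si](CC)(CC)CC)[C@H]1OC(=O)c1ccccc1)c1ccccc1
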